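**Retrosynthetic overview**
1. The C3–CH2CO2H bond is made last, by adding an acetic acid bis-silyl ketene acetal to the 1,2-dioxolan-3-ylium ion from 3-methoxydioxolane 13 (sets C3).
2. The only ring, the 1,2-dioxolane, is closed one stage earlier in a single operation that forms both C–O bonds: asymmetric conjugate addition of H2O2 to E-enone 10 (C5–O, sets C5) followed by peroxyhemiketalisation (C3–O).
3. Enone 10 comes from alkyne 8 by syn-carboalumination/acylation (fixes the E-trisubstituted alkene), and 8 from methyl ketone 6.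
4. Ketone 6 (side-chain stereocentre) comes from Cu-catalysed asymmetric conjugate addition of MeMgBr to enone 5, made by cross-metathesis of 10-phenyl-1-decene with methyl vinyl ketone.

Assumption: the SMILES is read as 2-[(3R,5R)-3,5-dimethyl-5-[(2R)-2-methyl-10-phenyldecyl]-1,2-dioxolan-3-yl]acetic acid (ring methyls cis); the enantiomer of each chiral catalyst or ligand is the one that gives the stated face selectivity.

**Step 1**
Reactants: 1 10-bromo-1-decene; 2 phenylmagnesium bromide
Product: 3 10-phenyl-1-decene
Conditions: Li2CuCl4 (3 mol %), THF, 0 °C → rt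
Reagents that add atoms: none
Why: Copper-catalysed Kochi-type Csp2–Csp3 Grignard cross-coupling with a primary alkyl bromide leaves the remote terminal alkene untouched; no stereocentre is formed.

**Step 2**
Reactants: 3 10-phenyl-1-decene; 4 methyl vinyl ketone
Product: 5 (E)-12-phenyldodec-3-en-2-one
Conditions: Hoveyda–Grubbs II (2 mol %), 4 (3 equiv), CH2Cl2, 40 °C
Reagents that add atoms: none
Why: Olefin cross-metathesis of a terminal alkene with an electron-poor enone partner is E-selective and driven by loss of ethylene; no stereocentre is formed.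

**Step 3**
Reactants: 5 (E)-12-phenyldodec-3-en-2-one
Product: 6 (R)-4-methyl-12-phenyldodecan-2-one
Conditions: MeMgBr (1.2 equiv), CuBr·SMe2 (5 mol %), Josiphos SL-J001 (6 mol %, enantiomer giving 4R), t-BuOMe, −75 °C; then 1 M HCl
Reagents that add atoms: methylmagnesium bromide, C[Mg]Br
Why: Copper/Josiphos-catalysed asymmetric conjugate addition of MeMgBr to a linear aliphatic E-enone delivers methyl to the Re face of C4 under ligand control, setting the side-chain stereocentre (R) in high ee.

**Step 4**
Reactants: 6 (R)-4-methyl-12-phenyldodecan-2-one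
Product: 8 (R)-4-methyl-12-phenyldodec-1-yne, via enol diethyl phosphate 7 (not isolated)
Conditions: LDA (1.1 equiv), THF, −78 °C; ClP(O)(OEt)2, −78 °C → rt; LDA (2.3 equiv), −78 °C → rt; H2O
Reagents that add atoms: none
Why: Negishi methyl ketone-to-alkyne protocol (kinetic enolisation at CH3, O-phosphorylation, then elimination to the acetylide); the β-stereocentre has no acidic hydrogen and is retained.

**Step 5**
Reactants: 8 (R)-4-methyl-12-phenyldodec-1-yne
Product: 10 (3E,6R)-4,6-dimethyl-14-phenyltetradec-3-en-2-one, via alkenylalane 9 (not isolated)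
Conditions: Me3Al (2.2 equiv), Cp2ZrCl2 (25 mol %), CH2Cl2, 0 °C → rt; then AcCl (3 equiv), Pd(PPh3)4 (5 mol %), THF, 0 °C → rt; 1 M HCl
Reagents that add atoms: trimethylaluminium, C[Al](C)C; acetyl chloride, CC(=O)Cl
Why: Zirconium-catalysed Negishi carboalumination adds CH3 and Al syn across the alkyne (Al at C1), and palladium-catalysed acylation of the alkenylalane proceeds with retention, giving the geometrically pure E-trisubstituted enone; no new stereocentre.

**Step 6**
Reactants: 10 (3E,6R)-4,6-dimethyl-14-phenyltetradec-3-en-2-one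
Product: 12 (5R)-3,5-dimethyl-5-[(2R)-2-methyl-10-phenyldecyl]-1,2-dioxolan-3-ol (both C3 anomers), via beta-hydroperoxy ketone 11 (not isolated)
Conditions: 9-amino-9-deoxy-epi-quinine·2 CF3CO2H (10 mol %; quinidine-derived pseudo-enantiomer if the facial sense is reversed), 50% aq. H2O2 (3 equiv), 1,4-dioxane, 30 °C
Reagents that add atoms: hydrogen peroxide, OO
Why: Proposed new method: the primary amine forms an iminium ion whose chiral ammonium/trifluoroacetate ion pair steers H2O2 to the Re face of the β-carbon (C4 of 10), the E-iminium reacting faster than the Z-isomer that equilibrates through the dienamine (as in enantioconvergent iminium transfer hydrogenations of β-methyl-β-alkyl enals), so the tetrasubstituted C–OO centre (ring C5, R) is set by catalyst control and the hydroperoxide then closes on the ketone to form the second C–O bond and the dioxolane ring; the closest known reaction is the cinchona-primary-amine-catalysed hydroperoxidation of β-monosubstituted acyclic enones to peroxyhemiketals, which has not been shown for acyclic β,β-dialkyl enones.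

**Step 7**
Reactants: 12 (5R)-3,5-dimethyl-5-[(2R)-2-methyl-10-phenyldecyl]-1,2-dioxolan-3-ol
Product: 13 (5R)-3-methoxy-3,5-dimethyl-5-[(2R)-2-methyl-10-phenyldecyl]-1,2-dioxolane (both C3 epimers)
Conditions: MeOH, PPTS (10 mol %), 4 Å MS, rt
Reagents that add atoms: methanol, CO
Why: Acid-catalysed peroxyketalisation (exchange of the anomeric OH for OMe through the peroxycarbenium ion) is the standard way to store 1,2-dioxolan-3-ols as ionisable 3-alkoxy derivatives; C5 is untouched and the C3 epimer ratio is irrelevant because C3 is planarised in step 8.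

**Step 8**
Reactants: 13 (5R)-3-methoxy-3,5-dimethyl-5-[(2R)-2-methyl-10-phenyldecyl]-1,2-dioxolane
Product: 16 2-[(3R,5R)-3,5-dimethyl-5-[(2R)-2-methyl-10-phenyldecyl]-1,2-dioxolan-3-yl]acetic acid, via dioxolan-3-ylium ion 14 (not isolated), via trimethylsilyl ester 15 (not isolated)
Conditions: CH2=C(OSiMe3)2 (2.5 equiv), chiral IDPi acid (3 mol %, enantiomer giving Si-face attack), toluene, −78 → −40 °C; then H2O/THF, 0 °C
Reagents that add atoms: 1,1-bis(trimethylsilyloxy)ethene, C=C(O[Si](C)(C)C)O[Si](C)(C)C
Why: Proposed new method: silylation of the confined chiral imidodiphosphorimidate by the ketene acetal gives a silylium Lewis acid that abstracts methoxide from 13 to form the planar 1,2-dioxolan-3-ylium (peroxycarbenium) ion paired with the chiral anion, and the ketene acetal adds to the Si face of C3 inside the chiral pocket (catalyst control, since the remote C5 substituents give no useful bias), so C3 becomes R with the two ring methyls cis and aqueous work-up frees the acid; the closest known reactions are IDPi-catalysed Mukaiyama-type additions of silyl ketene acetals to cyclic oxocarbenium ions from lactol acetates and the non-stereoselective Lewis-acid homologation of 3-alkoxy-1,2-dioxolanes with silyl ketene acetals.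

**Compound list**
1 | 10-bromo-1-decene | C=CCCCCCCCCBr | starting material
2 | phenylmagnesium bromide | Br[Mg]c1ccccc1 | starting material
3 | 10-phenyl-1-decene | C=CCCCCCCCCc1ccccc1 | intermediate
4 | methyl vinyl ketone (but-3-en-2-one) | CC(=O)C=C | starting material
5 | (E)-12-phenyldodec-3-en-2-one | CC(=O)/C=C/CCCCCCCCc1ccccc1 | intermediate
6 | (R)-4-methyl-12-phenyldodecan-2-one | CC(=O)C[C@H](C)CCCCCCCCc1ccccc1 | intermediate
7 | diethyl (R)-4-methyl-12-phenyldodec-1-en-2-yl phosphate (formed in situ) | C=C(OP(=O)(OCC)OCC)C[C@H](C)CCCCCCCCc1ccccc1 | intermediate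
8 | (R)-4-methyl-12-phenyldodec-1-yne | C#CC[C@H](C)CCCCCCCCc1ccccc1 | intermediate
9 | [(1E,4R)-2,4-dimethyl-12-phenyldodec-1-en-1-yl]dimethylalane (formed in situ) | C[Al](C)/C=C(\C)C[C@H](C)CCCCCCCCc1ccccc1 | intermediate
10 | (3E,6R)-4,6-dimethyl-14-phenyltetradec-3-en-2-one | CC(=O)/C=C(\C)C[C@H](C)CCCCCCCCc1ccccc1 | intermediate
11 | (4R,6R)-4-hydroperoxy-4,6-dimethyl-14-phenyltetradecan-2-one (formed in situ) | C[C@H](CCCCCCCCc1ccccc1)C[C@](OO)(C)CC(C)=O | intermediate
12 | (5R)-3,5-dimethyl-5-[(2R)-2-methyl-10-phenyldecyl]-1,2-dioxolan-3-ol (C3 anomers) | C[C@H](CCCCCCCCc1ccccc1)C[C@]1(C)CC(C)(O)OO1 | intermediate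
13 | (5R)-3-methoxy-3,5-dimethyl-5-[(2R)-2-methyl-10-phenyldecyl]-1,2-dioxolane (C3 epimers) | C[C@H](CCCCCCCCc1ccccc1)C[C@]1(C)CC(C)(OC)OO1 | intermediate
14 | (5R)-3,5-dimethyl-5-[(2R)-2-methyl-10-phenyldecyl]-1,2-dioxolan-3-ylium, IDPi ion pair (formed in situ) | C[C@H](CCCCCCCCc1ccccc1)C[C@]1(C)CC(C)=[O+]O1 | intermediate
15 | trimethylsilyl 2-[(3R,5R)-3,5-dimethyl-5-[(2R)-2-methyl-10-phenyldecyl]-1,2-dioxolan-3-yl]acetate (formed in situ) | C[C@H](CCCCCCCCc1ccccc1)C[C@]1(C)C[C@](C)(CC(=O)O[Si](C)(C)C)OO1 | intermediate
16 | 2-[(3R,5R)-3,5-dimethyl-5-[(2R)-2-methyl-10-phenyldecyl]-1,2-dioxolan-3-yl]acetic acid | C[C@H](CCCCCCCCc1ccccc1)C[C@]1(C)C[C@](C)(CC(=O)O)OO1 | target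

**Totals**
Total steps: 8. Longest linear sequence: 8 (1/2 → 3 → 5 → 6 → 8 → 10 → 12 → 13 → 16).

**Steps most likely to fail, with fallbacks**

Step 6 (proposed new hydroperoxidation) is the main risk. The β,β-disubstituted enone may form the iminium slowly, E/Z scrambling through the dienamine may erode selectivity at C5, and epoxide closure may compete with hemiketal trapping. Any minor C5 epimer is a diastereomer of 12 and can be removed by chromatography. The fallback uses known chemistry and sets out from 6. Kinetic silylation (LDA, Et3SiCl) gives the triethylsilyl enol ether F1. Cobalt-catalysed peroxidation (Co(thd)2, O2, Et3SiH) gives the bis-silyl monoperoxyketal F2. SnCl4-mediated peroxycarbenium [3+2] annulation with methyl 3-methylbut-3-enoate gives the dioxolane methyl ester F3 as a mixture of C3/C5 isomers. The (3R,5R) isomer is isolated by preparative HPLC and saponified (LiOH, THF/H2O), coming back to the route at 16.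

Step 8 (proposed new catalyst-controlled addition) is the second risk. The chiral anion may discriminate the faces of the tertiary peroxycarbenium ion poorly, or the ion may fragment. The fallback uses known chemistry and sets out from 13. SnCl4-mediated allylation with allyltrimethylsilane gives the 3-allyl dioxolane F4 without stereocontrol at C3, and the (3S,5R) epimer is separated. Ozonolysis (O3, CH2Cl2/MeOH, −78 °C; Me2S) gives the aldehyde F5, and Pinnick oxidation (NaClO2, NaH2PO4, 2-methyl-2-butene) comes back to the route at 16.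

Step 5 is the third risk. Carboalumination of the β-branched alkyne may be incomplete, and excess Me3Al consumes acetyl chloride in the acylation. The fallback sets out from 6. A TiCl4-mediated Mukaiyama aldol with 2-(trimethylsilyloxy)propene gives the β-hydroxy ketone F6. Dehydration (MsCl, Et3N, then DBU) and chromatographic separation of the E isomer come back to the route at 10.

**Further compounds**
F1 | step 6 | triethyl{[(4R)-4-methyl-12-phenyldodec-1-en-2-yl]oxy}silane | C=C(O[Si](CC)(CC)CC)C[C@H](C)CCCCCCCCc1ccccc1
F2 | step 6 | triethyl{[(4R)-4-methyl-12-phenyl-2-(triethylsilylperoxy)dodecan-2-yl]oxy}silane | CC(O[Si](CC)(CC)CC)(OO[Si](CC)(CC)CC)C[C@H](C)CCCCCCCCc1ccccc1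
F3 | step 6 | methyl 2-[(3R,5R)-3,5-dimethyl-5-[(2R)-2-methyl-10-phenyldecyl]-1,2-dioxolan-3-yl]acetate | C[C@H](CCCCCCCCc1ccccc1)C[C@]1(C)C[C@](C)(CC(=O)OC)OO1
F4 | step 8 | (3S,5R)-3-allyl-3,5-dimethyl-5-[(2R)-2-methyl-10-phenyldecyl]-1,2-dioxolane | C[C@H](CCCCCCCCc1ccccc1)C[C@]1(C)C[C@](C)(CC=C)OO1
F5 | step 8 | 2-[(3R,5R)-3,5-dimethyl-5-[(2R)-2-methyl-10-phenyldecyl]-1,2-dioxolan-3-yl]acetaldehyde | C[C@H](CCCCCCCCc1ccccc1)C[C@]1(C)C[C@](C)(CC=O)OO1
F6 | step 5 | (6R)-4-hydroxy-4,6-dimethyl-14-phenyltetradecan-2-one | CC(=O)CC(C)(O)C[C@H](C)CCCCCCCCc1ccccc1
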